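## Retrosynthetic overview

Numbering used throughout: ring C1 = ketone carbon, C2=C3 = alkene, C4 = allylic CH2, C5 = carbinol carbon, C6 = CH2 between C5 and C1; side chain C1' = CH2 on C5, C2' = side-chain ketone carbon.

1. Enabling feature: C5 is a tertiary carbinol flanked by three CH2 groups, and C3, C1, C5, C2' carry the 1,3,5,7 oxygenation pattern of a polyketide. With C3 raised to a ketone, ring bond C4–C5 is the bond of a β-hydroxy ketone, the same aldol closure the presumed polyketide biosynthesis would use.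
2. Endgame retron: enone (C1=O, C2=C3) ⇐ Stork–Danheiser transposition of a 3-alkoxy enone with its carbonyl at C3 ⇐ β-keto dioxolane (C3 ketone, C1 ketal); the C2' ketone ⇐ silyl-protected carbinol.
3. Key disconnection C4–C5: (R)-proline-catalysed intramolecular aldol of the methyl ketone terminus (C4H3–C3=O) onto the C5 ketone of an acyclic 1,5-diketone. This one step closes the only carbocycle and sets the only stereocentre.
4. The acyclic precursor comes from three commercial pieces: dimethyl 3-oxoglutarate (C2–C1–C6 plus carbonyl carbons C3 and C5, C1 masked as dioxolane), MeMgBr (C4 and C1'), and linoleyl alcohol (C2' and the (Z,Z)-dienyl chain), joined by a boron aldol at C1'–C2'.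
5. Ring order: dioxolane (protecting ring, step 1, opened in step 8), then the six-membered carbocycle (step 7); there is no other ring.

Key step: step 7

Remark 1: the C2' carbinol centre created in step 5 is not controlled and is carried as both configurations in compounds 8–14 (SMILES without a descriptor there); step 10 oxidises it to the ketone, so the target is a single stereoisomer.

Remark 2: the sense of induction in step 7 is assigned by atom-for-atom analogy with the Hajos–Parrish cyclization; should it prove opposite, (S)-proline would be used in the same step.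

## Route

Step 1
Reactants: 1 dimethyl 3-oxopentanedioate
Product: 2 dimethyl 2,2'-(1,3-dioxolane-2,2-diyl)diacetate
Conditions: ethylene glycol, BF3·OEt2, CH2Cl2, rt
Reagents that add atoms: ethylene glycol OCCO
Why: Lewis-acid-catalysed ketalization of the ketone between two ester-bearing methylenes, chosen over protic acid and heat to avoid self-condensation; no stereocentre is formed.

Step 2
Reactants: 2 dimethyl 2,2'-(1,3-dioxolane-2,2-diyl)diacetate
Product: 3 2,2'-(1,3-dioxolane-2,2-diyl)bis(N-methoxy-N-methylacetamide)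
Conditions: MeNH(OMe)·HCl, AlMe3, CH2Cl2, 0 °C to rt; aq. Rochelle salt
Reagents that add atoms: N,O-dimethylhydroxylamine hydrochloride CNOC.Cl
Why: Aluminium-amide aminolysis of both esters (Weinreb amide formation) under non-basic conditions, so the α-methylenes are not deprotonated and the β-ketal is not eliminated; no stereocentre.

Step 3
Reactants: 3 2,2'-(1,3-dioxolane-2,2-diyl)bis(N-methoxy-N-methylacetamide)
Product: 4 1,1'-(1,3-dioxolane-2,2-diyl)di(propan-2-one)
Conditions: MeMgBr (2.6 equiv), THF, −78 to 0 °C; aq. NH4Cl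
Reagents that add atoms: methylmagnesium bromide C[Mg]Br
Why: Weinreb ketone synthesis, in which the chelated tetrahedral adducts stop at mono-addition and release both methyl ketones only on neutral work-up, so the 1,5-diketone cannot aldolize in the flask; no stereocentre.

Step 4
Reactants: 5 (9Z,12Z)-octadeca-9,12-dien-1-ol (linoleyl alcohol)
Product: 6 (9Z,12Z)-octadeca-9,12-dienal
Conditions: Dess–Martin periodinane, pyridine, CH2Cl2, 0 °C to rt
Reagents that add atoms: none
Why: Dess–Martin oxidation of a primary alcohol to the aldehyde under buffered, non-basic conditions that should leave the skipped (Z,Z)-diene unisomerised; no stereocentre.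

Step 5
Reactants: 4 1,1'-(1,3-dioxolane-2,2-diyl)di(propan-2-one) (3 equiv), 6 (9Z,12Z)-octadeca-9,12-dienal
Product: 8 1-{2-[(12Z,15Z)-4-hydroxy-2-oxohenicosa-12,15-dien-1-yl]-1,3-dioxolan-2-yl}propan-2-one, via boron enolate 7 (not isolated)
Conditions: (c-C6H11)2BCl, Et3N, Et2O, −78 °C; then 6, −78 to −20 °C; MeOH, pH 7 buffer, H2O2, 0 °C
Reagents that add atoms: none
Why: Boron-mediated aldol addition in which (c-C6H11)2BCl/Et3N enolizes one methyl ketone of 4 at its methyl group and the enol borinate adds to the aldehyde but not to the second ketone, the excess of 4 suppressing double addition; the new C2' carbinol centre forms without control and is erased in step 10.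

Step 6
Reactants: 8 1-{2-[(12Z,15Z)-4-hydroxy-2-oxohenicosa-12,15-dien-1-yl]-1,3-dioxolan-2-yl}propan-2-one
Product: 9 1-{2-[(12Z,15Z)-2-oxo-4-[(triethylsilyl)oxy]henicosa-12,15-dien-1-yl]-1,3-dioxolan-2-yl}propan-2-one
Conditions: TESCl, imidazole, DMF, 0 °C to rt
Reagents that add atoms: chlorotriethylsilane CC[Si](Cl)(CC)CC
Why: Imidazole-promoted silyl ether formation at the only hydroxyl, which should block retro-aldol cleavage and dehydration of the β-hydroxy ketone under the amine catalysis of step 7; no stereocentre changes.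

Step 7
Reactants: 9 1-{2-[(12Z,15Z)-2-oxo-4-[(triethylsilyl)oxy]henicosa-12,15-dien-1-yl]-1,3-dioxolan-2-yl}propan-2-one
Product: 11 (9R)-9-hydroxy-9-[(10Z,13Z)-2-[(triethylsilyl)oxy]nonadeca-10,13-dien-1-yl]-1,4-dioxaspiro[4.5]decan-7-one, via enamine 10 (not isolated)
Conditions: (R)-proline (30 mol%), DMSO, rt
Reagents that add atoms: none
Why: (R)-Proline should condense with the less hindered methyl ketone (C3) to give enamine 10 at the methyl terminus, whose CH2= carbon (C4) adds to the C5 ketone activated by a hydrogen bond from the carboxylic acid, and iminium hydrolysis then releases ketol 11 and the catalyst. The closest known reaction type is the Hajos–Parrish-type proline-catalysed intramolecular aldol of triketones and of acyclic heptane-2,6-diones to six-membered ketols. The six-membered ring closes in the 6-(enolendo)-exo-trig mode, helped by the gem-dialkoxy substitution at C1 (Thorpe–Ingold effect) and by the β-oxygen substituents on both sides of C5 that raise its electrophilicity. The C5 stereocentre is set by the catalyst: the acid-bound carbonyl oxygen and the enamine are held in a chair-like transition state, and mapping donor, tether and acceptor onto the Hajos–Parrish case (where (S)-proline puts the hydroxyl on the opposite face) predicts the (9R)-ketol from (R)-proline, which is (5S) in the target. The step needs regioselectivity (C4 onto C5, not C1' onto C3), which enamine formation at the methyl ketone and the branching at C2' next to C1' should secure. It must also stop at the ketol, which the mild, acid-free conditions should allow.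

Step 8
Reactants: 11 (9R)-9-hydroxy-9-[(10Z,13Z)-2-[(triethylsilyl)oxy]nonadeca-10,13-dien-1-yl]-1,4-dioxaspiro[4.5]decan-7-one
Product: 12 (5S)-5-hydroxy-3-(2-hydroxyethoxy)-5-[(10Z,13Z)-2-[(triethylsilyl)oxy]nonadeca-10,13-dien-1-yl]cyclohex-2-en-1-one
Conditions: CSA (5 mol%), CH2Cl2, 0 °C to rt
Reagents that add atoms: none
Why: Acid-catalysed ring-opening isomerization (β-elimination of one ketal oxygen through the oxocarbenium ion) should convert the β-keto dioxolane into the conjugated 3-alkoxy enone, the preferred form of a cyclohexane-1,3-dione monoketal, placing the carbonyl at C3 and the enol ether at C1 for the Stork–Danheiser transposition without touching C5.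

Step 9
Reactants: 12 (5S)-5-hydroxy-3-(2-hydroxyethoxy)-5-[(10Z,13Z)-2-[(triethylsilyl)oxy]nonadeca-10,13-dien-1-yl]cyclohex-2-en-1-one
Product: 14 (5S)-5-hydroxy-5-[(10Z,13Z)-2-hydroxynonadeca-10,13-dien-1-yl]cyclohex-2-en-1-one, via allylic alcohol 13 (not isolated)
Conditions: i-Bu2AlH (5 equiv), THF, −78 to 0 °C; then 1 M HCl, THF, 0 °C to rt
Reagents that add atoms: water O
Why: Stork–Danheiser transposition, in which 1,2-reduction of the vinylogous ester carbonyl (C3) and acid hydrolysis of the 3-alkoxy allylic alcohol 13 with loss of the C3 hydroxyl should give the enone with C1 as ketone and C2=C3 as alkene, the aqueous acid also cleaving the triethylsilyl ether; C5 is not involved and the transient C3 carbinol centre is lost again.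

Step 10
Reactants: 14 (5S)-5-hydroxy-5-[(10Z,13Z)-2-hydroxynonadeca-10,13-dien-1-yl]cyclohex-2-en-1-one
Product: 15 (5S)-5-hydroxy-5-[(10Z,13Z)-2-oxononadeca-10,13-dien-1-yl]cyclohex-2-en-1-one
Conditions: Dess–Martin periodinane, pyridine, CH2Cl2, 0 °C
Reagents that add atoms: none
Why: Dess–Martin oxidation of the only secondary alcohol (the tertiary C5 hydroxyl cannot be oxidised) should convert both C2' epimers into the single ketone under buffered conditions too mild for retro-aldol cleavage or dehydration of the β-hydroxy ketone.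

## Compound list

1 | dimethyl 3-oxopentanedioate | COC(=O)CC(=O)CC(=O)OC | starting material
2 | dimethyl 2,2'-(1,3-dioxolane-2,2-diyl)diacetate | COC(=O)CC1(CC(=O)OC)OCCO1 | intermediate
3 | 2,2'-(1,3-dioxolane-2,2-diyl)bis(N-methoxy-N-methylacetamide) | CON(C)C(=O)CC1(CC(=O)N(C)OC)OCCO1 | intermediate
4 | 1,1'-(1,3-dioxolane-2,2-diyl)di(propan-2-one) | CC(=O)CC1(CC(C)=O)OCCO1 | intermediate
5 | (9Z,12Z)-octadeca-9,12-dien-1-ol | CCCCC/C=C\C/C=C\CCCCCCCCO | starting material
6 | (9Z,12Z)-octadeca-9,12-dienal | CCCCC/C=C\C/C=C\CCCCCCCC=O | intermediate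
7 | 1-{2-[2-(dicyclohexylboranyloxy)prop-2-en-1-yl]-1,3-dioxolan-2-yl}propan-2-one | CC(=O)CC1(CC(=C)OB(C2CCCCC2)C2CCCCC2)OCCO1 | intermediate
8 | 1-{2-[(12Z,15Z)-4-hydroxy-2-oxohenicosa-12,15-dien-1-yl]-1,3-dioxolan-2-yl}propan-2-one, both configurations at the carbinol carbon | CCCCC/C=C\C/C=C\CCCCCCCC(O)CC(=O)CC1(CC(C)=O)OCCO1 | intermediate
9 | 1-{2-[(12Z,15Z)-2-oxo-4-[(triethylsilyl)oxy]henicosa-12,15-dien-1-yl]-1,3-dioxolan-2-yl}propan-2-one, both configurations at the silyloxy carbon | CCCCC/C=C\C/C=C\CCCCCCCC(O[Si](CC)(CC)CC)CC(=O)CC1(CC(C)=O)OCCO1 | intermediate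
10 | (2R)-1-[3-(2-{(12Z,15Z)-2-oxo-4-[(triethylsilyl)oxy]henicosa-12,15-dien-1-yl}-1,3-dioxolan-2-yl)prop-1-en-2-yl]pyrrolidine-2-carboxylic acid | CCCCC/C=C\C/C=C\CCCCCCCC(O[Si](CC)(CC)CC)CC(=O)CC1(CC(=C)N2CCC[C@@H]2C(=O)O)OCCO1 | intermediate
11 | (9R)-9-hydroxy-9-[(10Z,13Z)-2-[(triethylsilyl)oxy]nonadeca-10,13-dien-1-yl]-1,4-dioxaspiro[4.5]decan-7-one, both configurations at the silyloxy carbon | CCCCC/C=C\C/C=C\CCCCCCCC(O[Si](CC)(CC)CC)C[C@@]1(O)CC(=O)CC2(OCCO2)C1 | intermediate
12 | (5S)-5-hydroxy-3-(2-hydroxyethoxy)-5-[(10Z,13Z)-2-[(triethylsilyl)oxy]nonadeca-10,13-dien-1-yl]cyclohex-2-en-1-one | CCCCC/C=C\C/C=C\CCCCCCCC(O[Si](CC)(CC)CC)C[C@@]1(O)CC(=O)C=C(OCCO)C1 | intermediate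
13 | (1S)-5-(2-hydroxyethoxy)-1-[(10Z,13Z)-2-[(triethylsilyl)oxy]nonadeca-10,13-dien-1-yl]cyclohex-4-ene-1,3-diol, both configurations at C3 | CCCCC/C=C\C/C=C\CCCCCCCC(O[Si](CC)(CC)CC)C[C@@]1(O)CC(O)C=C(OCCO)C1 | intermediate
14 | (5S)-5-hydroxy-5-[(10Z,13Z)-2-hydroxynonadeca-10,13-dien-1-yl]cyclohex-2-en-1-one, both configurations at the side-chain carbinol | CCCCC/C=C\C/C=C\CCCCCCCC(O)C[C@@]1(O)CC=CC(=O)C1 | intermediate
15 | (5S)-5-hydroxy-5-[(10Z,13Z)-2-oxononadeca-10,13-dien-1-yl]cyclohex-2-en-1-one | CCCCC/C=C\C/C=C\CCCCCCCC(=O)C[C@@]1(O)CC=CC(=O)C1 | target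

## Step count and risks

Total step count: 10. Longest linear sequence: 9 steps (1, 2, 3, 5, 6, 7, 8, 9, 10); step 4 is a one-step side branch.

**Step 7.** What may go wrong: poor facial discrimination at the flexible acyclic C5 ketone, slow turnover, or further dehydration of the ketol by the amine catalyst. The fallback gives up asymmetric induction for racemic ring closure followed by enzymatic resolution. It sets out from 9, which is cyclised with an achiral amine salt (pyrrolidinium acetate, CH2Cl2, rt) to the racemic ketol F1. An Evans–Saksena reduction (Me4NBH(OAc)3, MeCN/AcOH, −20 °C), directed by the tertiary hydroxyl, should give the racemic trans-diol F2. Lipase-catalysed kinetic resolution (Candida antarctica lipase B, vinyl acetate, MTBE) should, by the usual empirical size rule, leave the diol of the required configuration F3 unreacted and convert its enantiomer into the acetate F4, which is separated. Mesylation of the secondary hydroxyl of F3 (MsCl, Et3N, CH2Cl2, 0 °C) gives the mesylate F5. Hydrolysis of the dioxolane and the silyl ether (PPTS, acetone/H2O, 50 °C) gives the β-mesyloxy ketone F6, and E1cB elimination (Et3N, CH2Cl2, 0 °C) comes back to the route at 14.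

**Step 5.** What may go wrong: the enol borinate of the symmetric diketone adds to its own second ketone to give a cyclic ketol, or a second aldehyde is taken up. The fallback replaces the metal enolate by an isolated enol silane. It sets out from 4, which is silylated twice under kinetic conditions (LiN(i-Pr)2, TMSCl present from the start, THF, −78 °C) to the bis(silyl enol ether) F7. A Mukaiyama aldol with one equivalent of 6 (BF3·OEt2, CH2Cl2, −78 °C) gives the mono-adduct F8, whose remaining enol silane is hydrolysed on work-up (aq. citric acid), returning to the route at 8.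

**Step 9.** What may go wrong: at the acid stage the liberated side-chain hydroxyl adds to the new enone (intramolecular oxa-Michael to a bridged ether), or the alkoxy enone loses the tertiary hydroxyl and aromatizes. The fallback oxidises C2' before the enone exists and uses an acetate as leaving group instead of the enol-ether route. It sets out from 11, which is reduced (NaBH4, MeOH, 0 °C) to the diol F9. Selective acetylation of the secondary hydroxyl (Ac2O, pyridine, DMAP, 0 °C) gives the acetate F10. Hydrolysis of the dioxolane and the silyl ether (PPTS, acetone/H2O, 50 °C) gives the β-acetoxy ketone F11. Dess–Martin oxidation of the side-chain carbinol gives the acetoxy diketone F12, and E1cB loss of acetic acid (Et3N, CH2Cl2, 0 °C) comes back to the route at 15.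

## Further compounds

F1 | step 7 | 9-hydroxy-9-[(10Z,13Z)-2-[(triethylsilyl)oxy]nonadeca-10,13-dien-1-yl]-1,4-dioxaspiro[4.5]decan-7-one, racemic at C9 | CCCCC/C=C\C/C=C\CCCCCCCC(O[Si](CC)(CC)CC)CC1(O)CC(=O)CC2(OCCO2)C1
F2 | step 7 | racemic trans-diol, (7S,9R)- and (7R,9S)-7-[(10Z,13Z)-2-[(triethylsilyl)oxy]nonadeca-10,13-dien-1-yl]-1,4-dioxaspiro[4.5]decane-7,9-diol | CCCCC/C=C\C/C=C\CCCCCCCC(O[Si](CC)(CC)CC)C[C@@]1(O)C[C@@H](O)CC2(OCCO2)C1.CCCCC/C=C\C/C=C\CCCCCCCC(O[Si](CC)(CC)CC)C[C@]1(O)C[C@H](O)CC2(OCCO2)C1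
F3 | step 7 | (7S,9R)-7-[(10Z,13Z)-2-[(triethylsilyl)oxy]nonadeca-10,13-dien-1-yl]-1,4-dioxaspiro[4.5]decane-7,9-diol | CCCCC/C=C\C/C=C\CCCCCCCC(O[Si](CC)(CC)CC)C[C@@]1(O)C[C@@H](O)CC2(OCCO2)C1
F4 | step 7 | (7S,9R)-9-hydroxy-9-[(10Z,13Z)-2-[(triethylsilyl)oxy]nonadeca-10,13-dien-1-yl]-1,4-dioxaspiro[4.5]decan-7-yl acetate (acetate of the unwanted enantiomer) | CCCCC/C=C\C/C=C\CCCCCCCC(O[Si](CC)(CC)CC)C[C@]1(O)C[C@H](OC(C)=O)CC2(OCCO2)C1
F5 | step 7 | (7R,9R)-9-hydroxy-9-[(10Z,13Z)-2-[(triethylsilyl)oxy]nonadeca-10,13-dien-1-yl]-1,4-dioxaspiro[4.5]decan-7-yl methanesulfonate | CCCCC/C=C\C/C=C\CCCCCCCC(O[Si](CC)(CC)CC)C[C@@]1(O)C[C@@H](OS(C)(=O)=O)CC2(OCCO2)C1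
F6 | step 7 | (1R,3R)-3-hydroxy-3-[(10Z,13Z)-2-hydroxynonadeca-10,13-dien-1-yl]-5-oxocyclohexyl methanesulfonate | CCCCC/C=C\C/C=C\CCCCCCCC(O)C[C@@]1(O)C[C@@H](OS(C)(=O)=O)CC(=O)C1
F7 | step 5 | 2,2-bis[2-(trimethylsilyloxy)prop-2-en-1-yl]-1,3-dioxolane | C=C(O[Si](C)(C)C)CC1(CC(=C)O[Si](C)(C)C)OCCO1
F8 | step 5 | (12Z,15Z)-4-hydroxy-1-{2-[2-(trimethylsilyloxy)prop-2-en-1-yl]-1,3-dioxolan-2-yl}henicosa-12,15-dien-2-one | CCCCC/C=C\C/C=C\CCCCCCCC(O)CC(=O)CC1(CC(=C)O[Si](C)(C)C)OCCO1
F9 | step 9 | 7-[(10Z,13Z)-2-[(triethylsilyl)oxy]nonadeca-10,13-dien-1-yl]-1,4-dioxaspiro[4.5]decane-7,9-diol, tertiary carbinol configured as in 11, both configurations at C9 | CCCCC/C=C\C/C=C\CCCCCCCC(O[Si](CC)(CC)CC)C[C@@]1(O)CC(O)CC2(OCCO2)C1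
F10 | step 9 | 9-hydroxy-9-[(10Z,13Z)-2-[(triethylsilyl)oxy]nonadeca-10,13-dien-1-yl]-1,4-dioxaspiro[4.5]decan-7-yl acetate, tertiary carbinol configured as in 11, both configurations at C7 | CCCCC/C=C\C/C=C\CCCCCCCC(O[Si](CC)(CC)CC)C[C@@]1(O)CC(OC(C)=O)CC2(OCCO2)C1
F11 | step 9 | 3-hydroxy-3-[(10Z,13Z)-2-hydroxynonadeca-10,13-dien-1-yl]-5-oxocyclohexyl acetate, tertiary carbinol configured as in 11 | CCCCC/C=C\C/C=C\CCCCCCCC(O)C[C@@]1(O)CC(OC(C)=O)CC(=O)C1
F12 | step 9 | 3-hydroxy-5-oxo-3-[(10Z,13Z)-2-oxononadeca-10,13-dien-1-yl]cyclohexyl acetate, tertiary carbinol configured as in 11 | CCCCC/C=C\C/C=C\CCCCCCCC(=O)C[C@@]1(O)CC(OC(C)=O)CC(=O)C1
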